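1. Chain numbering: C1≡C2–C3=C4–C5–C6(OAc)–C7–C8–C9=C10–C11–C12–C13(Br)–C14–C15, ring O between C7 and C12. Target 24 ⇐ acetylation and desilylation ⇐ C13 bromide by inversion of a threo alcohol ⇐ EtMgBr addition to a C12 aldehyde; Z-enyne ⇐ Peterson olefination of a C4 aldehyde.
2. Oxepene ester 13 ⇐ vinyl oxetane 10 + ethyl diazoacetate 11: an oxonium ylide [2,3]-shift makes C11–C12 and C9=C10 (and O–C12) at once and expands the four-membered ring to the seven-membered ring.
3. Enabling feature: the oxetane ring O–C7–C8–C9 with the C10=C11 vinyl group on C9, trans to the C7 side chain; its C9–O bond is allylic and strained, and the C9 stereocentre is erased after it has steered C7, C6 and C12.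
4. Oxetane 9 ⇐ 4-exo opening of the cis C6–C7 epoxide by the C9 alkoxide ⇐ hydroxyl-directed epoxidation of Z-alkene 5 ⇐ alkyne 1 + (S)-epichlorohydrin 2.
5. Ring order: oxirane (C6–C7), then oxetane (O, C7, C8, C9), then oxepene (O, C7 to C12).

Key step: step 7

Remark: the target is read as (6S,7S,12R,13S,3Z); compounds 1, 2, 11 and 16 are taken as commercially available; TBS = tert-butyldimethylsilyl, TIPS = triisopropylsilyl.

Step 1
Reactants: 1 tert-butyl(but-3-yn-1-yloxy)dimethylsilane; 2 (S)-epichlorohydrin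
Product: 4 (2S)-7-(TBS-oxy)-1-chlorohept-4-yn-2-ol, via lithium acetylide 3 (not isolated)
Conditions: n-BuLi, THF, −78 °C; BF3·OEt2; then 2, −78 °C
Reagents that add atoms: none
Why: BF3-promoted opening of the epoxide by the lithium acetylide (epoxide alkynylation) should occur by SN2 attack at the unsubstituted ring carbon, so the C9 stereocentre of 2 is carried over unchanged and the chloride is not displaced at −78 °C.

Step 2
Reactants: 4 (2S)-7-(TBS-oxy)-1-chlorohept-4-yn-2-ol
Product: 5 (2S,4Z)-7-(TBS-oxy)-1-chlorohept-4-en-2-ol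
Conditions: H2 (1 atm), Pd/CaCO3 poisoned with Pb(OAc)2 (Lindlar catalyst), quinoline, EtOAc, rt
Reagents that add atoms: none
Why: Lindlar semihydrogenation adds H2 syn and should stop at the Z-alkene that a cis-epoxide requires, while the alkyl chloride and the silyl ether are inert.

Step 3
Reactants: 5 (2S,4Z)-7-(TBS-oxy)-1-chlorohept-4-en-2-ol
Product: 6 (2S)-1-chloro-3-[(2R,3S)-3-(2-(TBS-oxy)ethyl)oxiran-2-yl]propan-2-ol
Conditions: VO(acac)2 (cat.), t-BuOOH, CH2Cl2, 0 °C to rt
Reagents that add atoms: tert-butyl hydroperoxide, CC(C)(C)OO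
Why: Hydroxyl-directed epoxidation of the Z-homoallylic alcohol should pass through a chair-like vanadate ester with the C9 CH2Cl group equatorial and the Z-substituent turned away from the ring, so oxygen is delivered syn to the C9 oxygen and the C9 centre sets C7 (R) and C6 (S) of the cis-epoxide.

Step 4
Reactants: 6 (2S)-1-chloro-3-[(2R,3S)-3-(2-(TBS-oxy)ethyl)oxiran-2-yl]propan-2-ol
Product: 8 (2S)-1-[(2R,3S)-3-(2-(TBS-oxy)ethyl)oxiran-2-yl]but-3-en-2-ol, via bis-epoxide 7 (not isolated)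
Conditions: Me3S+ I− (4 equiv), n-BuLi (3.8 equiv), THF, −10 °C to rt
Reagents that add atoms: trimethylsulfonium iodide, C[S+](C)C.[I-]
Why: The chlorohydrin alkoxide closes to terminal epoxide 7, dimethylsulfonium methylide opens it at CH2 and the sulfonium betaine loses dimethyl sulfide (Corey–Chaykovsky-type one-carbon homologation of an epoxide to an allylic alcohol), so the vinyl carbinol forms without touching the C9–O bond or the more hindered cis-epoxide.

Step 5
Reactants: 8 (2S)-1-[(2R,3S)-3-(2-(TBS-oxy)ethyl)oxiran-2-yl]but-3-en-2-ol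
Product: 9 (1S)-3-(TBS-oxy)-1-[(2S,4S)-4-ethenyloxetan-2-yl]propan-1-ol
Conditions: KOt-Bu (0.2 equiv), t-BuOH/THF, 40 °C
Reagents that add atoms: none
Why: Under basic conditions the C9 alkoxide should open the epoxide in the 4-exo-tet mode (5-endo attack at C6 is stereoelectronically disfavoured) with inversion at C7, giving the trans-2,4-disubstituted oxetane with C7 (S) and the free C6 (S) hydroxyl (intramolecular epoxide opening); a 1,3-silyl shift would be harmless because step 6 silylates the other oxygen.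

Step 6
Reactants: 9 (1S)-3-(TBS-oxy)-1-[(2S,4S)-4-ethenyloxetan-2-yl]propan-1-ol
Product: 10 (2S,4S)-2-[(1S)-1,3-bis(TBS-oxy)propyl]-4-ethenyloxetane
Conditions: TBSCl, imidazole, DMF, rt
Reagents that add atoms: tert-butyldimethylsilyl chloride, CC(C)(C)[Si](C)(C)Cl
Why: Silylation of the secondary alcohol under non-acidic conditions spares the acid-labile vinyl oxetane and removes the only O–H bond that could intercept the carbene of step 7.

Step 7
Reactants: 10 (2S,4S)-2-[(1S)-1,3-bis(TBS-oxy)propyl]-4-ethenyloxetane; 11 ethyl diazoacetate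
Product: 13 ethyl (2R,7S)-7-[(1S)-1,3-bis(TBS-oxy)propyl]-2,3,6,7-tetrahydrooxepine-2-carboxylate, via oxonium ylide 12 (not isolated)
Conditions: Cu(CF3COCHCOCH3)2 (5 mol %), CH2Cl2, reflux, slow addition of 11
Reagents that add atoms: none
Why: The copper carbene from 11 is captured by the oxetane oxygen, the most basic and exposed ether oxygen, on the ring face anti to the C7 side chain and therefore syn to the C9 vinyl group of the trans-oxetane, and the resulting oxonium ylide 12 undergoes a [2,3]-sigmatropic shift that makes the C11–C12 bond and the C9=C10 double bond while the allylic C9–O bond of the strained ring breaks. The closest known reaction type is the copper-catalysed ring expansion of 2-vinyl oxetanes and vinyl oxiranes by diazo esters through oxonium ylides. The oxepene is closed by C11–C12 bond formation in a five-centre envelope transition state fused to the four-membered ring, a three-atom ring expansion (four to seven) that can only give the Z ring alkene. C12 is the only new stereocentre and is controlled by C7: with the carbene carbon on the face opposite the C7 substituent, the ester should take the exo position anti to C7 about the O–C12 bond, which places H12 cis to H7 (12R, 2,7-cis), and the C9 centre is erased. The step needs ylide formation to outrun cyclopropanation of the vinyl group and the [2,3] shift to outrun the [1,2] shift, which the acetylacetonate-type copper catalyst, slow addition of 11, the silyl-shielded side-chain oxygens and the strain released through the allylic C9–O bond should secure.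

Step 8
Reactants: 13 ethyl (2R,7S)-7-[(1S)-1,3-bis(TBS-oxy)propyl]-2,3,6,7-tetrahydrooxepine-2-carboxylate
Product: 14 ethyl (2R,7S)-7-[(1S)-1-(TBS-oxy)-3-hydroxypropyl]-2,3,6,7-tetrahydrooxepine-2-carboxylate
Conditions: HF·pyridine, pyridine, THF, 0 °C
Reagents that add atoms: none
Why: Buffered HF·pyridine should cleave the unhindered primary silyl ether much faster than the secondary one flanked by the ring (selective desilylation), without touching the ester or epimerising C12.

Step 9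
Reactants: 14 ethyl (2R,7S)-7-[(1S)-1-(TBS-oxy)-3-hydroxypropyl]-2,3,6,7-tetrahydrooxepine-2-carboxylate
Product: 15 ethyl (2R,7S)-7-[(1S)-1-(TBS-oxy)-3-oxopropyl]-2,3,6,7-tetrahydrooxepine-2-carboxylate
Conditions: Dess–Martin periodinane, NaHCO3, CH2Cl2, rt
Reagents that add atoms: none
Why: Dess–Martin oxidation under buffered neutral conditions should give the β-silyloxy aldehyde without β-elimination and without epimerising C6 or C12.

Step 10
Reactants: 15 ethyl (2R,7S)-7-[(1S)-1-(TBS-oxy)-3-oxopropyl]-2,3,6,7-tetrahydrooxepine-2-carboxylate; 16 1,3-bis(triisopropylsilyl)propyne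
Product: 19 ethyl (2R,7S)-7-[(1S,3Z)-1-(TBS-oxy)-6-(TIPS)hex-3-en-5-yn-1-yl]-2,3,6,7-tetrahydrooxepine-2-carboxylate, via lithiated propyne 17 (not isolated), via β-silyl alkoxide 18 (not isolated)
Conditions: 16, n-BuLi, THF, −78 °C; then 15, −78 °C to rt
Reagents that add atoms: none
Why: The lithiated bis-silyl propyne adds to the aldehyde far faster than to the ester at −78 °C and the β-silyl alkoxide undergoes syn-elimination (Peterson olefination), in which the bulky triisopropylsilyl groups favour the anti adduct and hence the Z-enyne.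

Step 11
Reactants: 19 ethyl (2R,7S)-7-[(1S,3Z)-1-(TBS-oxy)-6-(TIPS)hex-3-en-5-yn-1-yl]-2,3,6,7-tetrahydrooxepine-2-carboxylate
Product: 20 (2R,7S)-7-[(1S,3Z)-1-(TBS-oxy)-6-(TIPS)hex-3-en-5-yn-1-yl]-2,3,6,7-tetrahydrooxepine-2-carbaldehyde
Conditions: i-Bu2AlH, CH2Cl2, −78 °C
Reagents that add atoms: none
Why: The α-alkoxy ester forms a chelated tetrahedral aluminate at −78 °C that collapses to the aldehyde only on work-up (partial ester reduction), and these non-basic conditions should leave C12 and the silylated enyne untouched.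

Step 12
Reactants: 20 (2R,7S)-7-[(1S,3Z)-1-(TBS-oxy)-6-(TIPS)hex-3-en-5-yn-1-yl]-2,3,6,7-tetrahydrooxepine-2-carbaldehyde
Product: 21 (1R)-1-{(2R,7S)-7-[(1S,3Z)-1-(TBS-oxy)-6-(TIPS)hex-3-en-5-yn-1-yl]-2,3,6,7-tetrahydrooxepin-2-yl}propan-1-ol
Conditions: MgBr2·OEt2, CH2Cl2, −78 °C; then EtMgBr
Reagents that add atoms: ethylmagnesium bromide, CC[Mg]Br
Why: Magnesium chelated between the aldehyde oxygen and the ring oxygen (Cram chelate) should direct the Grignard addition to the face on the side of H12, setting C13 as the (R)-alcohol, threo to the ring oxygen.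

Step 13
Reactants: 21 (1R)-1-{(2R,7S)-7-[(1S,3Z)-1-(TBS-oxy)-6-(TIPS)hex-3-en-5-yn-1-yl]-2,3,6,7-tetrahydrooxepin-2-yl}propan-1-ol
Product: 22 (2R,7S)-2-[(1S)-1-bromopropyl]-7-[(1S,3Z)-1-(TBS-oxy)-6-(TIPS)hex-3-en-5-yn-1-yl]-2,3,6,7-tetrahydrooxepine
Conditions: CBr4, P(n-C8H17)3, 1-methylcyclohexene, toluene, 70 °C
Reagents that add atoms: carbon tetrabromide, BrC(Br)(Br)Br
Why: Appel-type bromination through the alkoxyphosphonium ion should proceed by SN2 displacement with inversion, turning the (13R)-alcohol into the (13S)-bromide under neutral conditions that the hindered silyl ether, the silylated enyne and the ring alkene tolerate.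

Step 14
Reactants: 22 (2R,7S)-2-[(1S)-1-bromopropyl]-7-[(1S,3Z)-1-(TBS-oxy)-6-(TIPS)hex-3-en-5-yn-1-yl]-2,3,6,7-tetrahydrooxepine
Product: 23 (1S,3Z)-1-{(2S,7R)-7-[(1S)-1-bromopropyl]-2,3,6,7-tetrahydrooxepin-2-yl}hex-3-en-5-yn-1-ol
Conditions: Bu4NF, AcOH, THF, 0 °C to rt
Reagents that add atoms: none
Why: Fluoride removes the alkynyl and the O-silyl group in one operation (desilylation), and the acetic acid buffer keeps the C6 oxygen protonated so that it should not displace the C13 bromide.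

Step 15
Reactants: 23 (1S,3Z)-1-{(2S,7R)-7-[(1S)-1-bromopropyl]-2,3,6,7-tetrahydrooxepin-2-yl}hex-3-en-5-yn-1-ol
Product: 24 (1S,3Z)-1-{(2S,7R)-7-[(1S)-1-bromopropyl]-2,3,6,7-tetrahydrooxepin-2-yl}hex-3-en-5-yn-1-yl acetate
Conditions: Ac2O, pyridine, DMAP (cat.), CH2Cl2, 0 °C to rt
Reagents that add atoms: acetic anhydride, CC(=O)OC(C)=O
Why: DMAP-catalysed acylation of the secondary alcohol (esterification) proceeds with retention at C6 and should leave the terminal alkyne, both alkenes and the bromide untouched.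

Compound list
1 | tert-butyl(but-3-yn-1-yloxy)dimethylsilane | C#CCCO[Si](C)(C)C(C)(C)C | starting material
2 | (S)-epichlorohydrin | ClC[C@@H]1CO1 | starting material
3 | lithium acetylide of 1 | [Li]C#CCCO[Si](C)(C)C(C)(C)C | intermediate (not isolated)
4 | (2S)-7-(TBS-oxy)-1-chlorohept-4-yn-2-ol | ClC[C@@H](O)CC#CCCO[Si](C)(C)C(C)(C)C | intermediate
5 | (2S,4Z)-7-(TBS-oxy)-1-chlorohept-4-en-2-ol | ClC[C@@H](O)C/C=C\CCO[Si](C)(C)C(C)(C)C | intermediate
6 | (2S)-1-chloro-3-[(2R,3S)-3-(2-(TBS-oxy)ethyl)oxiran-2-yl]propan-2-ol | ClC[C@@H](O)C[C@H]1O[C@H]1CCO[Si](C)(C)C(C)(C)C | intermediate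
7 | (2R,3S)-2-{[(2S)-oxiran-2-yl]methyl}-3-(2-(TBS-oxy)ethyl)oxirane | C1O[C@H]1C[C@H]2O[C@H]2CCO[Si](C)(C)C(C)(C)C | intermediate (not isolated)
8 | (2S)-1-[(2R,3S)-3-(2-(TBS-oxy)ethyl)oxiran-2-yl]but-3-en-2-ol | C=C[C@@H](O)C[C@H]1O[C@H]1CCO[Si](C)(C)C(C)(C)C | intermediate
9 | (1S)-3-(TBS-oxy)-1-[(2S,4S)-4-ethenyloxetan-2-yl]propan-1-ol | C=C[C@@H]1C[C@H](O1)[C@@H](O)CCO[Si](C)(C)C(C)(C)C | intermediate
10 | (2S,4S)-2-[(1S)-1,3-bis(TBS-oxy)propyl]-4-ethenyloxetane | C=C[C@@H]1C[C@H](O1)[C@@H](O[Si](C)(C)C(C)(C)C)CCO[Si](C)(C)C(C)(C)C | intermediate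
11 | ethyl diazoacetate | CCOC(=O)C=[N+]=[N-] | starting material
12 | oxonium ylide of 10 (oxetane oxygen bearing the ethoxycarbonylmethylide carbon, syn to the vinyl group) | C=C[C@@H]1C[C@H]([O+]1[CH-]C(=O)OCC)[C@@H](O[Si](C)(C)C(C)(C)C)CCO[Si](C)(C)C(C)(C)C | intermediate (not isolated)
13 | ethyl (2R,7S)-7-[(1S)-1,3-bis(TBS-oxy)propyl]-2,3,6,7-tetrahydrooxepine-2-carboxylate | CCOC(=O)[C@H]1CC=CC[C@H](O1)[C@@H](O[Si](C)(C)C(C)(C)C)CCO[Si](C)(C)C(C)(C)C | intermediate
14 | ethyl (2R,7S)-7-[(1S)-1-(TBS-oxy)-3-hydroxypropyl]-2,3,6,7-tetrahydrooxepine-2-carboxylate | CCOC(=O)[C@H]1CC=CC[C@H](O1)[C@@H](O[Si](C)(C)C(C)(C)C)CCO | intermediate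
15 | ethyl (2R,7S)-7-[(1S)-1-(TBS-oxy)-3-oxopropyl]-2,3,6,7-tetrahydrooxepine-2-carboxylate | CCOC(=O)[C@H]1CC=CC[C@H](O1)[C@@H](O[Si](C)(C)C(C)(C)C)CC=O | intermediate
16 | 1,3-bis(triisopropylsilyl)propyne | CC(C)[Si](C(C)C)(C(C)C)CC#C[Si](C(C)C)(C(C)C)C(C)C | starting material
17 | 3-lithio-1,3-bis(triisopropylsilyl)propyne | CC(C)[Si](C(C)C)(C(C)C)C([Li])C#C[Si](C(C)C)(C(C)C)C(C)C | intermediate (not isolated)
18 | lithium β-silyl alkoxide adduct of 15 and 17 (the two new centres anti; both aldehyde-face isomers, left unassigned in the SMILES) | CCOC(=O)[C@H]1CC=CC[C@H](O1)[C@@H](O[Si](C)(C)C(C)(C)C)CC(O[Li])C(C#C[Si](C(C)C)(C(C)C)C(C)C)[Si](C(C)C)(C(C)C)C(C)C | intermediate (not isolated)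
19 | ethyl (2R,7S)-7-[(1S,3Z)-1-(TBS-oxy)-6-(TIPS)hex-3-en-5-yn-1-yl]-2,3,6,7-tetrahydrooxepine-2-carboxylate | CCOC(=O)[C@H]1CC=CC[C@H](O1)[C@@H](O[Si](C)(C)C(C)(C)C)C/C=C\C#C[Si](C(C)C)(C(C)C)C(C)C | intermediate
20 | (2R,7S)-7-[(1S,3Z)-1-(TBS-oxy)-6-(TIPS)hex-3-en-5-yn-1-yl]-2,3,6,7-tetrahydrooxepine-2-carbaldehyde | O=C[C@H]1CC=CC[C@H](O1)[C@@H](O[Si](C)(C)C(C)(C)C)C/C=C\C#C[Si](C(C)C)(C(C)C)C(C)C | intermediate
21 | (1R)-1-{(2R,7S)-7-[(1S,3Z)-1-(TBS-oxy)-6-(TIPS)hex-3-en-5-yn-1-yl]-2,3,6,7-tetrahydrooxepin-2-yl}propan-1-ol | CC[C@@H](O)[C@H]1CC=CC[C@H](O1)[C@@H](O[Si](C)(C)C(C)(C)C)C/C=C\C#C[Si](C(C)C)(C(C)C)C(C)C | intermediate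
22 | (2R,7S)-2-[(1S)-1-bromopropyl]-7-[(1S,3Z)-1-(TBS-oxy)-6-(TIPS)hex-3-en-5-yn-1-yl]-2,3,6,7-tetrahydrooxepine | CC[C@H](Br)[C@H]1CC=CC[C@H](O1)[C@@H](O[Si](C)(C)C(C)(C)C)C/C=C\C#C[Si](C(C)C)(C(C)C)C(C)C | intermediate
23 | (1S,3Z)-1-{(2S,7R)-7-[(1S)-1-bromopropyl]-2,3,6,7-tetrahydrooxepin-2-yl}hex-3-en-5-yn-1-ol | C#C/C=C\C[C@H](O)[C@@H]1CC=CC[C@H]([C@@H](Br)CC)O1 | intermediate
24 | (1S,3Z)-1-{(2S,7R)-7-[(1S)-1-bromopropyl]-2,3,6,7-tetrahydrooxepin-2-yl}hex-3-en-5-yn-1-yl acetate | C#C/C=C\C[C@H](OC(C)=O)[C@@H]1CC=CC[C@H]([C@@H](Br)CC)O1 | target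

Total step count: 15. Longest linear sequence: 15 steps (1 and 2 to 24).

Steps most likely to fail

Step 7. The copper carbene may add to the C10=C11 double bond (cyclopropanation), the ylide may collapse by a [1,2] shift to a tetrahydrofuran, or it may rearrange through the endo arrangement and erode the cis relationship at C12. Fallback (ring closure by alkene metathesis, C12 set by a chiral auxiliary), setting out from 10 and returning at 13:
- The allylic C9–O bond is cleaved with hydride delivery to C11 (Pd(PPh3)4, LiBHEt3, THF) to give (3S,4S,6E)-1,3-bis(TBS-oxy)oct-6-en-4-ol F1.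
- O-Alkylation (NaH, BrCH2CO2H, THF) gives the glycolic acid ether F2.
- Mixed anhydride formation (t-BuCOCl, Et3N) and acylation of lithiated (S)-4-benzyloxazolidin-2-one gives the imide F3.
- The sodium enolate (NaN(SiMe3)2, THF, −78 °C) is alkylated with allyl iodide anti to the benzyl group to give the (2R)-pent-4-enoyl imide F4.
- Ring-closing metathesis with the second-generation Grubbs catalyst RuCl2(=CHPh)(PCy3)(H2IMes) in CH2Cl2 at reflux, with loss of propene, gives the oxepene imide F5.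
- Ethanolysis (EtOMgBr, EtOH, 0 °C) removes the auxiliary and gives ester 13.

Step 13. The ring oxygen may participate in the ionising alkoxyphosphonium ion (three-membered oxonium), which would give retention or a ring-enlarged bromide, and adventitious HBr may strip the silyl ether. Fallback (two-stage sulfonate displacement in place of in situ activation), setting out from 21 and returning at 22: the alcohol is converted with retention into the chloromethanesulfonate F6 (ClCH2SO2Cl, pyridine, CH2Cl2, 0 °C), which is displaced by bromide under non-ionising SN2 conditions (LiBr, DMF, rt to 40 °C).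

Step 3. Facial discrimination in the directed oxygen transfer may be insufficient, or the Lewis-acidic metal may open the epoxy alcohol. Fallback (electrophilic cyclisation with 1,3-induction through a six-membered carbonate in place of metal-directed epoxidation), setting out from 5 and returning at 7:
- The alcohol is converted into the tert-butyl carbonate F7 (Boc2O, DMAP, MeCN).
- IBr (toluene, −85 °C) closes it to the cis-4,6-disubstituted iodocarbonate F8, both ring substituents equatorial.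
- Methanolysis (K2CO3, MeOH) frees the C7 and C9 alkoxides, which displace iodide and chloride to give bis-epoxide 7, the intermediate of step 4; the ylide homologation (Me3S+ I−, n-BuLi) then continues to 8.

Further compounds
F1 | step 7 | (3S,4S,6E)-1,3-bis(TBS-oxy)oct-6-en-4-ol | C/C=C/C[C@H](O)[C@@H](O[Si](C)(C)C(C)(C)C)CCO[Si](C)(C)C(C)(C)C
F2 | step 7 | 2-{[(3S,4S,6E)-1,3-bis(TBS-oxy)oct-6-en-4-yl]oxy}acetic acid | C/C=C/C[C@H](OCC(=O)O)[C@@H](O[Si](C)(C)C(C)(C)C)CCO[Si](C)(C)C(C)(C)C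
F3 | step 7 | (4S)-4-benzyl-3-(2-{[(3S,4S,6E)-1,3-bis(TBS-oxy)oct-6-en-4-yl]oxy}acetyl)oxazolidin-2-one | C/C=C/C[C@H](OCC(=O)N1[C@@H](Cc2ccccc2)COC1=O)[C@@H](O[Si](C)(C)C(C)(C)C)CCO[Si](C)(C)C(C)(C)C
F4 | step 7 | (4S)-4-benzyl-3-[(2R)-2-{[(3S,4S,6E)-1,3-bis(TBS-oxy)oct-6-en-4-yl]oxy}pent-4-enoyl]oxazolidin-2-one | C/C=C/C[C@H](O[C@H](CC=C)C(=O)N1[C@@H](Cc2ccccc2)COC1=O)[C@@H](O[Si](C)(C)C(C)(C)C)CCO[Si](C)(C)C(C)(C)C
F5 | step 7 | (4S)-4-benzyl-3-{[(2R,7S)-7-[(1S)-1,3-bis(TBS-oxy)propyl]-2,3,6,7-tetrahydrooxepin-2-yl]carbonyl}oxazolidin-2-one | O=C([C@H]1CC=CC[C@H](O1)[C@@H](O[Si](C)(C)C(C)(C)C)CCO[Si](C)(C)C(C)(C)C)N2[C@@H](Cc3ccccc3)COC2=O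
F6 | step 13 | (1R)-1-{(2R,7S)-7-[(1S,3Z)-1-(TBS-oxy)-6-(TIPS)hex-3-en-5-yn-1-yl]-2,3,6,7-tetrahydrooxepin-2-yl}propyl chloromethanesulfonate | CC[C@@H](OS(=O)(=O)CCl)[C@H]1CC=CC[C@H](O1)[C@@H](O[Si](C)(C)C(C)(C)C)C/C=C\C#C[Si](C(C)C)(C(C)C)C(C)C
F7 | step 3 | tert-butyl (2S,4Z)-7-(TBS-oxy)-1-chlorohept-4-en-2-yl carbonate | ClC[C@@H](OC(=O)OC(C)(C)C)C/C=C\CCO[Si](C)(C)C(C)(C)C
F8 | step 3 | (4S,6R)-4-(chloromethyl)-6-[(1R)-3-(TBS-oxy)-1-iodopropyl]-1,3-dioxan-2-one | O=C1O[C@H](CCl)C[C@@H](O1)[C@H](I)CCO[Si](C)(C)C(C)(C)C
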